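Ring B and C5 are bought as (R)-carvone: its enone becomes C9/C8=C7 and its isopropenyl group becomes C4 with both geminal methyls. Everything rests on the C3–C4 disconnection of the unfunctionalised ring A (C1, C2, C3, C4, C5, C10). The precursor is a monocyclic keto aldehyde bearing a 3-oxopropyl chain on C10 trans to the isopropenyl group on C5. In one pot its tosylhydrazone undergoes iron-hydride hydrogen-atom transfer, 6-exo radical closure and loss of sulfinate and N2, so ring A closes, quaternary C4 is created and C3 ends as a bare CH2. The feature exploited is gem-dimethyl C4 beside ring-fusion C5. Methylenation and a B-alkyl Suzuki coupling then attach the arene.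

Key step: step 4

Remark: drimane numbering is used for all intermediates (ring A = C1–C5 and C10; ring B = C5–C10; C11 = benzylic CH2; C12 = methyl on C8). Compound 3 is carried on as its epimer mixture at the future C10, because that centre is planarised again in step 2.

Step 1
Reactants: 1 (R)-(–)-carvone
Product: 3 6-methylcarvone (epimers at the methyl-bearing carbon), via lithium dienolate 2 (not isolated)
Conditions: LiN(i-Pr)2 (LDA), THF, −78 °C; MeI, −78 → 0 °C
Reagents that add atoms: iodomethane, CI; lithium diisopropylamide, [Li+].CC(C)[N-]C(C)C (lithium stands only in 2)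
Why: Kinetic α′-deprotonation of the cross-conjugated enone followed by SN2 methylation (enolate alkylation) installs the future C10 methyl, and the new centre is flattened again in step 2.

Step 2
Reactants: 3 6-methylcarvone
Product: 5 (5S,6S)-6-allyl-2,6-dimethyl-5-(prop-1-en-2-yl)cyclohex-2-en-1-one, via methylated lithium dienolate 4 (not isolated)
Conditions: LiN(i-Pr)2 (LDA), THF, −78 → 0 °C; allyl bromide, −78 °C → rt
Reagents that add atoms: allyl bromide, C=CCBr; lithium diisopropylamide, [Li+].CC(C)[N-]C(C)C (lithium stands only in 4)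
Why: Enolate alkylation in which allyl bromide should attack dienolate 4 on the face anti to the C5 isopropenyl group, so the three-carbon chain (C1–C3) ends trans to it and the methyl cis, which sets C10 (S) under control of the carvone stereocentre.

Step 3
Reactants: 5 (5S,6S)-6-allyl-2,6-dimethyl-5-(prop-1-en-2-yl)cyclohex-2-en-1-one
Product: 6 3-[(1S,6S)-1,3-dimethyl-2-oxo-6-(prop-1-en-2-yl)cyclohex-3-en-1-yl]propanal
Conditions: PdCl2(PhCN)2 (cat.), CuCl2·2H2O (cat.), AgNO2 (cat.), O2 (1 atm), t-BuOH/MeNO2 15:1, rt
Reagents that add atoms: dioxygen, O=O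
Why: The nitrite-modified, aldehyde-selective Wacker oxidation places oxygen on the terminal carbon of monosubstituted alkenes, while the 1,1-disubstituted isopropenyl group and the electron-poor enone are poor substrates for divalent palladium, so only the allyl terminus (C3) should be oxidised.

Step 4
Reactants: 6 3-[(1S,6S)-1,3-dimethyl-2-oxo-6-(prop-1-en-2-yl)cyclohex-3-en-1-yl]propanal
Product: 10 (4aS,8aS)-2,5,5,8a-tetramethyl-4a,5,6,7,8,8a-hexahydronaphthalen-1(4H)-one (11-nordrim-7-en-9-one), via tosylhydrazone 7 (not isolated), via cyclised tosylhydrazide 8 (not isolated), via monoalkyl diazene 9 (not isolated)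
Conditions: TsNHNH2 (1.0 equiv), EtOH, rt; then Fe(acac)3 (0.3 equiv), PhSiH3 (2.5 equiv), 60 °C; then NaOAc, reflux
Reagents that add atoms: p-toluenesulfonyl hydrazide, Cc1ccc(cc1)S(=O)(=O)NN (its atoms stand only in 7, 8 and 9 and have left again in 10)
Why: Condensation should occur only at the unhindered aldehyde C3 (the C9 ketone is flanked by quaternary C10 and by C8) to give 7, and the iron hydride formed from Fe(acac)3 and PhSiH3 then transfers a hydrogen atom to the terminal CH2 of the isopropenyl group, turning that carbon into the second methyl and leaving a tertiary radical at C4. This nucleophilic radical adds to the electrophilic C=N carbon C3 in a 6-exo-trig closure of ring A (C3–C4 bond), and the sulfonyl-stabilised hydrazinyl radical is reduced by divalent iron and protonated by ethanol to 8. Heating with acetate eliminates p-toluenesulfinate to diazene 9, which loses N2 and leaves C3 as CH2, as in the Caglioti reduction of tosylhydrazones. The closest known reaction types are the iron-catalysed MHAT coupling of alkenes with sulfonylhydrazones, known in the intramolecular mode, and its traceless variant used for alkene hydromethylation. No stereocentre of the target is created: the trans ring fusion follows from the trans relation of chain and isopropenyl group fixed at C10 and C5 in step 2, and the transient C3 centre is erased. The step needs hydrogen-atom transfer to the 1,1-disubstituted alkene in preference to the enone, which the accessible terminal CH2 (against the internal trisubstituted C7=C8 bond) and the use of Fe(acac)3 in place of a manganese hydride source should secure, and the enone cannot trap the C4 radical because only a four-membered ring would result.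

Step 5
Reactants: 10 11-nordrim-7-en-9-one
Product: 11 (4aS,8aS)-2,5,5,8a-tetramethyl-1-methylidene-1,4,4a,5,6,7,8,8a-octahydronaphthalene (drima-7,9(11)-diene)
Conditions: Ph3PCH3Br, KOt-Bu, toluene, reflux
Reagents that add atoms: methyltriphenylphosphonium bromide, C[P+](c1ccccc1)(c1ccccc1)c1ccccc1.[Br-]
Why: Wittig methylenation under the high-temperature tert-butoxide protocol used for hindered ketones should convert the C9 ketone, which has no α-hydrogen at C10, into the exocyclic C9=C11 bond without touching C5 or C10.

Step 6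
Reactants: 12 methyl 2,3,4-trihydroxybenzoate
Product: 14 methyl 2,3,4-tris(methoxymethoxy)benzoate, via trisodium phenoxide 13 (not isolated)
Conditions: NaH, DMF, 0 °C, Ar; MOMCl, 0 °C → rt
Reagents that add atoms: chloromethyl methyl ether, COCCl; sodium hydride, [Na+].[H-] (sodium stands only in 13)
Why: Williamson-type O-alkylation, in which full deprotonation is used so that the 2-OH, hydrogen-bonded to the ester, also reacts.

Step 7
Reactants: 14 methyl 2,3,4-tris(methoxymethoxy)benzoate
Product: 15 methyl 5-bromo-2,3,4-tris(methoxymethoxy)benzoate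
Conditions: NBS, MeCN, 0 °C → rt
Reagents that add atoms: N-bromosuccinimide, O=C1CCC(=O)N1Br
Why: Electrophilic aromatic bromination should go to C5, which is ortho to the 4-oxygen, para to the 2-oxygen and meta to the ester, whereas C6 lies ortho to the deactivating ester.

Step 8
Reactants: 11 drima-7,9(11)-diene; 15 methyl 5-bromo-2,3,4-tris(methoxymethoxy)benzoate
Product: 17 methyl 2,3,4-tris(methoxymethoxy)-5-{[(1S,4aS,8aS)-2,5,5,8a-tetramethyl-1,4,4a,5,6,7,8,8a-octahydronaphthalen-1-yl]methyl}benzoate, via B-alkyl-9-BBN 16 (not isolated)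
Conditions: 9-BBN, THF, rt → 60 °C; then 15, PdCl2(dppf) (cat., dppf = 1,1′-bis(diphenylphosphino)ferrocene), aq. K3PO4, DMF, 60 °C
Reagents that add atoms: 9-borabicyclo[3.3.1]nonane, B1C2CCCC1CCC2 (boron stands only in 16; only its hydrogen stays in 17)
Why: Syn hydroboration of the terminal C9=C11 bond from the α face, opposite the axial C10 methyl, should put boron on C11 and hydrogen on C9 (9S, C11 equatorial), and the B-alkyl Suzuki–Miyaura coupling then forms the C11–aryl bond without touching C9 or the trisubstituted C7=C8 bond.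

Step 9
Reactants: 17 tris-MOM ether of the target
Product: 18 methyl 2,3,4-trihydroxy-5-{[(1S,4aS,8aS)-2,5,5,8a-tetramethyl-1,4,4a,5,6,7,8,8a-octahydronaphthalen-1-yl]methyl}benzoate (target)
Conditions: HCl (cat.), MeOH, 40 °C, Ar
Reagents that add atoms: none
Why: Acid-catalysed transacetalisation to methanol frees the three phenols under conditions that should be too mild to protonate the trisubstituted C7=C8 alkene, and the methyl ester is degenerate toward methanol.

Compound list
1 | (R)-(–)-carvone | O=C1C(C)=CC[C@@H](C(C)=C)C1 | starting material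
2 | lithium cross-conjugated dienolate of carvone | [Li+].[O-]C1=C[C@@H](CC=C1C)C(C)=C | intermediate (not isolated)
3 | (5R)-2,6-dimethyl-5-(prop-1-en-2-yl)cyclohex-2-en-1-one (6-methylcarvone, C6 epimers) | O=C1C(C)=CC[C@@H](C(C)=C)C1C | intermediate
4 | lithium dienolate of 6-methylcarvone | [Li+].[O-]C1=C(C)[C@@H](CC=C1C)C(C)=C | intermediate (not isolated)
5 | (5S,6S)-6-allyl-2,6-dimethyl-5-(prop-1-en-2-yl)cyclohex-2-en-1-one (allyl trans, methyl cis to isopropenyl) | O=C1C(C)=CC[C@@H](C(C)=C)[C@]1(C)CC=C | intermediate
6 | 3-[(1S,6S)-1,3-dimethyl-2-oxo-6-(prop-1-en-2-yl)cyclohex-3-en-1-yl]propanal | O=C1C(C)=CC[C@@H](C(C)=C)[C@]1(C)CCC=O | intermediate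
7 | (E)-tosylhydrazone of aldehyde 6 | O=C1C(C)=CC[C@@H](C(C)=C)[C@]1(C)CC/C=N/NS(=O)(=O)c1ccc(C)cc1 | intermediate (not isolated)
8 | 3-(2-tosylhydrazinyl)-11-nordrim-7-en-9-one (trans-fused, 5α-H, 10β-methyl; C3 epimers, centre erased) | O=C1C(C)=CC[C@H]2C(C)(C)C(NNS(=O)(=O)c3ccc(C)cc3)CC[C@]12C | intermediate (not isolated)
9 | 3-diazenyl-11-nordrim-7-en-9-one (C3 epimers, centre erased) | O=C1C(C)=CC[C@H]2C(C)(C)C(N=N)CC[C@]12C | intermediate (not isolated)
10 | (4aS,8aS)-2,5,5,8a-tetramethyl-4a,5,6,7,8,8a-hexahydronaphthalen-1(4H)-one (11-nordrim-7-en-9-one) | O=C1C(C)=CC[C@H]2C(C)(C)CCC[C@]12C | intermediate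
11 | (4aS,8aS)-2,5,5,8a-tetramethyl-1-methylidene-1,4,4a,5,6,7,8,8a-octahydronaphthalene | C=C1C(C)=CC[C@H]2C(C)(C)CCC[C@]12C | intermediate
12 | methyl 2,3,4-trihydroxybenzoate | COC(=O)c1ccc(O)c(O)c1O | starting material
13 | trisodium salt of methyl 2,3,4-trihydroxybenzoate | [Na+].[Na+].[Na+].COC(=O)c1ccc([O-])c([O-])c1[O-] | intermediate (not isolated)
14 | methyl 2,3,4-tris(methoxymethoxy)benzoate | COC(=O)c1ccc(OCOC)c(OCOC)c1OCOC | intermediate
15 | methyl 5-bromo-2,3,4-tris(methoxymethoxy)benzoate | COC(=O)c1cc(Br)c(OCOC)c(OCOC)c1OCOC | intermediate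
16 | 9-{[(1S,4aS,8aR)-2,5,5,8a-tetramethyl-1,4,4a,5,6,7,8,8a-octahydronaphthalen-1-yl]methyl}-9-borabicyclo[3.3.1]nonane | C(B1C2CCCC1CCC2)[C@H]1C(C)=CC[C@H]2C(C)(C)CCC[C@]12C | intermediate (not isolated)
17 | methyl 2,3,4-tris(methoxymethoxy)-5-{[(1S,4aS,8aS)-2,5,5,8a-tetramethyl-1,4,4a,5,6,7,8,8a-octahydronaphthalen-1-yl]methyl}benzoate | COC(=O)c1cc(C[C@H]2C(C)=CC[C@H]3C(C)(C)CCC[C@]23C)c(OCOC)c(OCOC)c1OCOC | intermediate
18 | methyl 2,3,4-trihydroxy-5-{[(1S,4aS,8aS)-2,5,5,8a-tetramethyl-1,4,4a,5,6,7,8,8a-octahydronaphthalen-1-yl]methyl}benzoate | COC(=O)c1cc(C[C@H]2C(C)=CC[C@H]3C(C)(C)CCC[C@]23C)c(O)c(O)c1O | target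

Total step count: 9. Longest linear sequence: 7 (steps 1, 2, 3, 4, 5, 8, 9).

Steps most likely to fail

Step 4. The tertiary C4 radical may be quenched to an isopropyl group faster than it closes onto the C=N bond, or the loss of sulfinate and N2 may stall at the hydrazide. The fallback swaps the traceless acceptor for a stronger, ester-activated one that is removed afterwards. It sets out from 3, whose dienolate 4 is alkylated with methyl 2-(bromomethyl)acrylate, again anti to the isopropenyl group. This gives methyl 2-{[(1S,6S)-1,3-dimethyl-2-oxo-6-(prop-1-en-2-yl)cyclohex-3-en-1-yl]methyl}acrylate F1. Fe(acac)3/PhSiH3 in EtOH at 60 °C should then close ring A by a 6-endo-trig Giese addition of the C4 radical to the acrylate CH2 (C3), giving methyl 9-oxo-11-nordrim-7-ene-2-carboxylate F2. LiOH in aqueous THF gives 9-oxo-11-nordrim-7-ene-2-carboxylic acid F3. Photoredox hydrodecarboxylation (9-mesityl-10-methylacridinium tetrafluoroborate, PhSSPh, i-Pr2NEt, CF3CH2OH, blue LED) removes the C2 carboxyl group, and the route is rejoined at 10.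

Step 3. Oxygen delivery may drift toward the internal carbon (methyl ketone formation), or palladium may isomerise the allyl group into conjugation-free internal alkenes. The fallback replaces the oxidation by hydroboration. It sets out from 5, and dicyclohexylborane (THF, 0 °C) should add only to the monosubstituted alkene. NaBO3·4H2O then gives (5S,6S)-6-(3-hydroxypropyl)-2,6-dimethyl-5-(prop-1-en-2-yl)cyclohex-2-en-1-one F4. Dess–Martin periodinane oxidises it to the aldehyde, rejoining the route at 6.

Step 8. The bulky borane may add slowly to the C9=C11 bond next to quaternary C10. The β-branched B-alkyl group may also transmetalate so slowly that protodeboronation takes over. The fallback reverses the polarity of the terpenoid partner and sets out from 11. BH3·THF (0 °C) followed by NaOH/H2O2 gives (–)-drimenol F5. I2, PPh3 and imidazole give drimenyl iodide F6. A nickel-catalysed reductive cross-electrophile coupling with 15 (NiBr2·glyme, 4,4′-di-tert-butyl-2,2′-bipyridine, Zn, DMA) forms the C11–aryl bond, rejoining the route at 17.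

Further compounds
F1 | step 4 | methyl 2-{[(1S,6S)-1,3-dimethyl-2-oxo-6-(prop-1-en-2-yl)cyclohex-3-en-1-yl]methyl}acrylate | O=C1C(C)=CC[C@@H](C(C)=C)[C@]1(C)CC(=C)C(=O)OC
F2 | step 4 | methyl 9-oxo-11-nordrim-7-ene-2-carboxylate (C2 epimers) | O=C1C(C)=CC[C@H]2C(C)(C)CC(C(=O)OC)C[C@]12C
F3 | step 4 | 9-oxo-11-nordrim-7-ene-2-carboxylic acid (C2 epimers) | O=C1C(C)=CC[C@H]2C(C)(C)CC(C(=O)O)C[C@]12C
F4 | step 3 | (5S,6S)-6-(3-hydroxypropyl)-2,6-dimethyl-5-(prop-1-en-2-yl)cyclohex-2-en-1-one | O=C1C(C)=CC[C@@H](C(C)=C)[C@]1(C)CCCO
F5 | step 8 | (–)-drimenol | OC[C@H]1C(C)=CC[C@H]2C(C)(C)CCC[C@]12C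
F6 | step 8 | drimenyl iodide | IC[C@H]1C(C)=CC[C@H]2C(C)(C)CCC[C@]12C
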